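Each turn of the first step gives back the Ve it takes, so the Ve of a flask stays at its charge.

    Eb + Ve → Ve + Yx (k1 = 129 /M/min)
    2 Eb → Uv (k2 = 7.88 × 10⁻⁴ /M/min)

the same everywhere: Eb 0.050 M; time 40 min

|  | Ve |
|---|---|
| dusk | 1 mol% |
| spring | 2 mol% |
| dawn | 4 mol% |
| midnight | 8 mol% |

* amount of Yx at the end, in percent of the Eb charged for dusk, spring, dawn, midnight, in this order
* how that number moves from the first to the last of them (hardly changes / falls all the way / rises, then falls / falls, then rises / rises all the way)

- percentages count the Eb that a species holds: one Uv counts as two
- a doubled species enters its step squared and goes two at a time
- a step back or a flat step of under half a point counts as no turn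
- "hardly changes" means that all values lie within two and a half points (for a concentration: within two and a half percent of the largest)
- run time (dusk): 40 min

1. Let x be the fraction of the charged Eb still present. With Ve constant, the first step removes x at a fixed pseudo-first-order rate constant, the constant of that step times the Ve concentration. In dusk this is 0.0645 /min.

2. That rate constant times the time allowed is the lifetime count 2.58, here for dusk. By the first step alone, the fraction x left at the end is e raised to minus the count.

3. In dusk the second step at the full charge has a rate constant of 7.88 × 10⁻⁵ /min, which is lower than the first step's by a factor of 819. This reckoning therefore sets the second step aside and takes Yx as one minus x.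

4. Spring looks nearly the same as dusk, with the same Eb and the same time, but it has twice the Ve. Its count is 5.16, and doubling a count squares the fraction left. By this reckoning dusk keeps 7.58 % of its Eb and ends at 92.4 % Yx, while spring keeps 0.574 % and ends at 99.4 % Yx.

5. Dawn and midnight have counts of 10.3 and 20.6. This reckoning therefore has the row rising all the way, with a flat top.

6. The forecast gives 92.4 %, 99.4 %, >99.9 % and >99.9 %, shape rises all the way, and says “Yx simply climbs with catalyst loading”.

7. The simulation gives 92.4 %, 99.4 %, 100 % and 100 %, and the row rises all the way. In dusk Ve stands at 100 % of its charge at the end, the half-life of Eb by the first step is 11 min, shorter than the 40 min allowed, and the count of 2.58 stands beside 7.6 % of the Eb left. In spring the count of 5.16 stands beside 0.57 % of the Eb left.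

All constants were chosen freely, and the outcome is calculated.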